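**Retrosynthetic overview**

1. Target 20 ⇒ C2–aryl bond: intramolecular ipso-arylation of the furanosyl oxocarbenium ion (O1=C2) by a 3,4-dimethoxyphenyl group held on the C4 oxygen through a temporary O–SiMe2 tether (methyl furanoside 17); the silicon is lost in the same operation.
2. Enabling feature: C2 is the acetal-level carbon next to the ring oxygen O1 of the oxolane, and the C4 hydroxyl lies 1,3-cis to the C2 aryl group on the same ring face, so a three-atom O4–Si–C(aryl) bridge can reach C2 only on the required face.
3. 17 ⇒ methyl furanoside 12 + chlorosilane 16 (from 4-bromoveratrole 13 and Me2SiCl2 14).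
4. 12 ⇒ acyclic vinyl diol monoester 10: the oxolane ring, the only ring formed in the route, is closed by ozonolysis of the vinyl group and acetalisation through the C5 hydroxyl.
5. 10 ⇒ Evans syn-aldol of crotonyl imide 4 with silyloxyacetaldehyde 5 (sets C3 and C4), reductive removal of the auxiliary, primary-selective veratroylation.

Key step: step 8

Assumption: the methyl furanosides 12 and 17 are carried as anomeric mixtures, because both anomers ionise to the same oxocarbenium ion in step 8.

**Route**

Step 1
Reactants: 1 (S)-4-benzyloxazolidin-2-one; 2 (E)-but-2-enoyl chloride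
Product: 4 (S)-4-benzyl-3-[(E)-but-2-enoyl]oxazolidin-2-one, via lithiated oxazolidinone 3 (not isolated)
Conditions: n-BuLi, THF, −78 °C; then 2, −78 → 0 °C
Reagents that add atoms: none
Why: N-Acylation of the lithiated oxazolidinone with an acid chloride is a standard imide formation that creates no stereocentre and leaves the auxiliary centre untouched.

Step 2
Reactants: 4 (S)-4-benzyl-3-[(E)-but-2-enoyl]oxazolidin-2-one; 5 2-[(tert-butyldimethylsilyl)oxy]acetaldehyde
Product: 7 (S)-4-benzyl-3-[(2S,3S)-4-{[tert-butyl(dimethyl)silyl]oxy}-2-ethenyl-3-hydroxybutanoyl]oxazolidin-2-one, via boron dienolate 6 (not isolated)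
Conditions: Bu2BOTf, Et3N, CH2Cl2, −78 → 0 °C; then 5, −78 → 0 °C; pH 7 buffer, MeOH, 30% H2O2, 0 °C
Reagents that add atoms: none
Why: Evans syn-aldol reaction of the (Z)-boron dienolate, which should react at its α-carbon through a closed Zimmerman–Traxler chair on the face away from the benzyl group of the (S)-auxiliary and so set both new centres (2S,3S, vinyl and hydroxyl syn) under auxiliary control.

Step 3
Reactants: 7 (S)-4-benzyl-3-[(2S,3S)-4-{[tert-butyl(dimethyl)silyl]oxy}-2-ethenyl-3-hydroxybutanoyl]oxazolidin-2-one
Product: 8 (2R,3S)-4-{[tert-butyl(dimethyl)silyl]oxy}-2-ethenylbutane-1,3-diol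
Conditions: LiBH4, MeOH (1 equiv), Et2O/THF, 0 °C
Reagents that add atoms: none
Why: Reductive cleavage of the N-acyl oxazolidinone with LiBH4 should release the primary alcohol and the recoverable auxiliary without touching either stereocentre (the descriptor at the vinyl-bearing carbon changes only because the priorities change).

Step 4
Reactants: 8 (2R,3S)-4-{[tert-butyl(dimethyl)silyl]oxy}-2-ethenylbutane-1,3-diol; 9 3,4-dimethoxybenzoyl chloride
Product: 10 (2R,3S)-4-{[tert-butyl(dimethyl)silyl]oxy}-2-ethenyl-3-hydroxybutyl 3,4-dimethoxybenzoate
Conditions: 9 (1.05 equiv), 2,4,6-collidine, CH2Cl2, −40 → 0 °C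
Reagents that add atoms: none
Why: Site-selective O-acylation, in which the aroyl chloride with a hindered pyridine base at low temperature should take the unhindered primary hydroxyl in preference to the secondary one, the primary ester also being the thermodynamically preferred regioisomer.

Step 5
Reactants: 10 (2R,3S)-4-{[tert-butyl(dimethyl)silyl]oxy}-2-ethenyl-3-hydroxybutyl 3,4-dimethoxybenzoate
Product: 12 [(3R,4S)-4-hydroxy-2-methoxyoxolan-3-yl]methyl 3,4-dimethoxybenzoate (both anomers), via aldehyde 11 (not isolated)
Conditions: O3, CH2Cl2/MeOH (3:1), −78 °C (Sudan Red 7B end point); Me2S, −78 °C → rt; then CSA (0.2 equiv), rt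
Reagents that add atoms: methanol, CO (anomeric OMe of 12); ozone, [O-][O+]=O (carbonyl O of 11 only, lost as water on acetal formation)
Why: Ozonolysis of the terminal alkene with reductive work-up should give the aldehyde, and acid in methanol then removes the primary TBS ether and closes the oxolane ring by 5-exo-trig attack of the C5 hydroxyl on the carbonyl followed by Fischer-type methyl acetal formation, with C3 and C4 untouched and the anomeric centre left as a mixture on purpose.

Step 6
Reactants: 13 4-bromo-1,2-dimethoxybenzene; 14 dichlorodimethylsilane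
Product: 16 chloro(3,4-dimethoxyphenyl)dimethylsilane, via aryllithium 15 (not isolated)
Conditions: n-BuLi, THF, −78 °C; then cannulation into 14 (4 equiv), THF, −78 °C → rt; distillation
Reagents that add atoms: none
Why: Bromine–lithium exchange followed by substitution at silicon, with inverse addition to an excess of the dichlorosilane so that mono-arylation should prevail.

Step 7
Reactants: 12 [(3R,4S)-4-hydroxy-2-methoxyoxolan-3-yl]methyl 3,4-dimethoxybenzoate (both anomers); 16 chloro(3,4-dimethoxyphenyl)dimethylsilane
Product: 17 [(3R,4S)-4-{[(3,4-dimethoxyphenyl)dimethylsilyl]oxy}-2-methoxyoxolan-3-yl]methyl 3,4-dimethoxybenzoate (both anomers)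
Conditions: imidazole, CH2Cl2, 0 °C → rt; filtration through Et3N-deactivated silica
Reagents that add atoms: none
Why: Standard silyl ether formation at the secondary C4 hydroxyl with a chlorosilane and imidazole, which installs the aryl group as a temporary O–Si–C tether and affects no stereocentre.

Step 8
Reactants: 17 [(3R,4S)-4-{[(3,4-dimethoxyphenyl)dimethylsilyl]oxy}-2-methoxyoxolan-3-yl]methyl 3,4-dimethoxybenzoate (both anomers)
Product: 20 [(2S,3R,4S)-2-(3,4-dimethoxyphenyl)-4-hydroxyoxolan-3-yl]methyl 3,4-dimethoxybenzoate, via oxocarbenium triflate 18 (not isolated), via silyl triflate 19 (not isolated)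
Conditions: TMSOTf (1.2 equiv), 2,6-di-tert-butyl-4-methylpyridine, CH2Cl2 (0.01 M), −78 → −40 °C; sat. aq NaHCO3; then AcOH/THF/H2O (3:1:1), rt
Reagents that add atoms: none
Why: Proposed new method: TMSOTf removes the anomeric methoxy group from either anomer of 17, so that both funnel into the one oxocarbenium ion 18 (O1=C2), whose C2 is attacked by the silicon-bearing ipso carbon of the tethered aryl group (para to a methoxy group, arenium ion stabilised by the β-silicon effect), after which triflate cleaves the C(aryl)–Si bond, restores the aromatic ring and leaves the silicon on O4 as silyl triflate 19, hydrolysed in the work-up to the free C4 hydroxyl. The closest known reaction type is the Lewis-acid-promoted ipso-Friedel–Crafts aryl delivery from a 2-O-(aryldimethylsilyl) group to the anomeric carbon of pyranosyl donors through a five-membered transition ring, together with the intermolecular Friedel–Crafts C-arylation of furanosyl oxocarbenium ions; new here is the 1,3-delivery from O4 through a six-membered transition ring on a furanosyl cation. No ring of the target is closed: the transient ring (C2, C3, C4, O4, Si, aryl C1) forms in the 6-exo-trig mode at the oxocarbenium carbon and the ipso (spiro) mode at the arene and is opened again at once by the C–Si cleavage. The new stereocentre C2 (S) is set by the tether, because the three-atom O4–Si–C(aryl) bridge can reach C2 only on the ring face that carries O4, which places the aryl group cis to the C4 oxygen and to the C3 CH2O arm; this is also the inside face of the envelope with the C4 silyloxy group pseudoaxial, so the intrinsic preference of the cation points the same way. The step needs facial selectivity, ipso rather than ortho attack on the arene and intramolecular rather than intermolecular transfer, which are secured by the tether geometry, by the β-silicon effect together with the smaller ring, and by high dilution. Reversible capture of 18 by the ester carbonyl as a cis-fused dioxanium ion only stores the cation, and the hindered pyridine base should suppress protodesilylation and acid-induced opening of the benzylic ether in the product.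

**Compound list**

1 | (S)-4-benzyloxazolidin-2-one | O=C1OC[C@H](Cc2ccccc2)N1 | starting material
2 | (E)-but-2-enoyl chloride (crotonyl chloride) | C/C=C/C(Cl)=O | starting material
3 | N-lithio-(S)-4-benzyloxazolidin-2-one | [Li+].O=C1OC[C@H](Cc2ccccc2)[N-]1 | intermediate (not isolated)
4 | (S)-4-benzyl-3-[(E)-but-2-enoyl]oxazolidin-2-one | C/C=C/C(=O)N1[C@@H](Cc2ccccc2)COC1=O | intermediate
5 | 2-[(tert-butyldimethylsilyl)oxy]acetaldehyde | O=CCO[Si](C)(C)C(C)(C)C | starting material
6 | dibutylboron (Z)-dienolate of 4 | C=C/C=C(\OB(CCCC)CCCC)N1[C@@H](Cc2ccccc2)COC1=O | intermediate (not isolated)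
7 | (S)-4-benzyl-3-[(2S,3S)-4-{[tert-butyl(dimethyl)silyl]oxy}-2-ethenyl-3-hydroxybutanoyl]oxazolidin-2-one | O=C1OC[C@H](Cc2ccccc2)N1C(=O)[C@@H](C=C)[C@H](O)CO[Si](C)(C)C(C)(C)C | intermediate
8 | (2R,3S)-4-{[tert-butyl(dimethyl)silyl]oxy}-2-ethenylbutane-1,3-diol | OC[C@@H](C=C)[C@H](O)CO[Si](C)(C)C(C)(C)C | intermediate
9 | 3,4-dimethoxybenzoyl chloride | COc1ccc(C(Cl)=O)cc1OC | starting material
10 | (2R,3S)-4-{[tert-butyl(dimethyl)silyl]oxy}-2-ethenyl-3-hydroxybutyl 3,4-dimethoxybenzoate | COc1ccc(C(=O)OC[C@@H](C=C)[C@H](O)CO[Si](C)(C)C(C)(C)C)cc1OC | intermediate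
11 | (2R,3S)-4-{[tert-butyl(dimethyl)silyl]oxy}-2-formyl-3-hydroxybutyl 3,4-dimethoxybenzoate | COc1ccc(C(=O)OC[C@@H](C=O)[C@H](O)CO[Si](C)(C)C(C)(C)C)cc1OC | intermediate (not isolated)
12 | [(3R,4S)-4-hydroxy-2-methoxyoxolan-3-yl]methyl 3,4-dimethoxybenzoate (both anomers) | COc1ccc(C(=O)OC[C@@H]2[C@H](O)COC2OC)cc1OC | intermediate
13 | 4-bromo-1,2-dimethoxybenzene | COc1ccc(Br)cc1OC | starting material
14 | dichlorodimethylsilane | C[Si](C)(Cl)Cl | starting material
15 | (3,4-dimethoxyphenyl)lithium | [Li]c1ccc(OC)c(OC)c1 | intermediate (not isolated)
16 | chloro(3,4-dimethoxyphenyl)dimethylsilane | COc1ccc([Si](C)(C)Cl)cc1OC | intermediate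
17 | [(3R,4S)-4-{[(3,4-dimethoxyphenyl)dimethylsilyl]oxy}-2-methoxyoxolan-3-yl]methyl 3,4-dimethoxybenzoate (both anomers) | COc1ccc(C(=O)OC[C@@H]2[C@H](O[Si](C)(C)c3ccc(OC)c(OC)c3)COC2OC)cc1OC | intermediate
18 | furanosyl oxocarbenium triflate: O1=C2 cation of 17 after loss of methoxide (3R,4S) | COc1ccc(C(=O)OC[C@@H]2[C@H](O[Si](C)(C)c3ccc(OC)c(OC)c3)C[O+]=C2)cc1OC.[O-]S(=O)(=O)C(F)(F)F | intermediate (not isolated)
19 | [(2S,3S,4S)-2-(3,4-dimethoxyphenyl)-4-({dimethyl[(trifluoromethanesulfonyl)oxy]silyl}oxy)oxolan-3-yl]methyl 3,4-dimethoxybenzoate (same arrangement in space as 20; the C3 descriptor changes by priority only) | COc1ccc(C(=O)OC[C@@H]2[C@H](O[Si](C)(C)OS(=O)(=O)C(F)(F)F)CO[C@@H]2c2ccc(OC)c(OC)c2)cc1OC | intermediate (not isolated)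
20 | [(2S,3R,4S)-2-(3,4-dimethoxyphenyl)-4-hydroxyoxolan-3-yl]methyl 3,4-dimethoxybenzoate (aryl, CH2O arm and hydroxyl all cis) | COc1ccc(C(=O)OC[C@@H]2[C@H](O)CO[C@@H]2c2ccc(OC)c(OC)c2)cc1OC | target

**Step count and risks**

Total step count: 8. Longest linear sequence: 7 steps (steps 1, 2, 3, 4, 5, 7, 8); the chlorosilane 16 is made in one side step (step 6).

Steps most likely to fail:

Step 8 (Proposed new method). The tethered transfer may fail through silyl exchange at the labile O–Si bond, protodesilylation of the arylsilane, or intermolecular aryl transfer, so that the aryl group is not delivered inside the molecule. The fallback uses known chemistry only and sets out from 12. Silylation with TBSCl and imidazole in DMF should give the 4-O-TBS methyl furanoside F1. Intermolecular Friedel–Crafts C-arylation of F1 with commercial 1,2-dimethoxybenzene (SnBr4, CH2Cl2, −78 °C, short reaction time for kinetic control) should pass through the same type of oxocarbenium ion, with inside attack cis to the pseudoaxial 4-silyloxy group and reaction of the arene para to a methoxy group, and give the all-cis C-aryl silyl ether F2. Buffered desilylation (TBAF/AcOH, THF, 0 °C) then comes back to the route at 20.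

Step 5. Competing oxidation of the electron-rich aroyl ring by ozone, and acid-induced β-elimination or epimerisation of the aldehyde before it is captured as the acetal, may erode the one-pot sequence. The fallback sets out from 10. Dihydroxylation of the vinyl group (cat. OsO4, NMO, acetone/H2O) should give the triol F3 as a mixture of epimers at the new carbinol carbon, which is of no consequence. Its terminal 1,2-diol is then cleaved with NaIO4 in buffered aqueous THF; the C4 hydroxyl is 1,3-related and the C5 oxygen is silylated, so only this glycol should react. This comes back to the route at aldehyde 11, which is taken at once into the acidic methanol stage of step 5.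

Step 4. Insufficient discrimination between the primary and the secondary hydroxyl (double acylation, or acylation at the secondary oxygen followed by migration) may lower the throughput. The fallback sets out from 8 and reaches 10 directly by a Mitsunobu esterification with commercial 3,4-dimethoxybenzoic acid (PPh3, DIAD, THF, 0 °C), in which the primary carbinol is activated selectively as the oxyphosphonium ion and displaced by the carboxylate; no new compound is passed.

**Further compounds**

F1 | step 8 | [(3R,4S)-4-{[tert-butyl(dimethyl)silyl]oxy}-2-methoxyoxolan-3-yl]methyl 3,4-dimethoxybenzoate (both anomers) | COc1ccc(C(=O)OC[C@@H]2[C@H](O[Si](C)(C)C(C)(C)C)COC2OC)cc1OC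
F2 | step 8 | [(2S,3S,4S)-4-{[tert-butyl(dimethyl)silyl]oxy}-2-(3,4-dimethoxyphenyl)oxolan-3-yl]methyl 3,4-dimethoxybenzoate | COc1ccc(C(=O)OC[C@@H]2[C@H](O[Si](C)(C)C(C)(C)C)CO[C@@H]2c2ccc(OC)c(OC)c2)cc1OC
F3 | step 5 | (2S,3S)-4-{[tert-butyl(dimethyl)silyl]oxy}-2-(1,2-dihydroxyethyl)-3-hydroxybutyl 3,4-dimethoxybenzoate (epimers at the new carbinol carbon) | COc1ccc(C(=O)OC[C@@H](C(O)CO)[C@H](O)CO[Si](C)(C)C(C)(C)C)cc1OC
F0 | step 4 | none | none
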